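Spring held twice the starting material of dusk, and so twice the enzyme, because the loading stayed at 0.1 mol%, yet at 120 min it showed about the same percentage of target: 12.9% against 12.0% in dusk and 12.4% in dawn.

all flasks: free enzyme 0.1 mol%
- dusk: starting material 0.014 M; second substrate 1 equiv; run made earlier
- dawn: starting material 0.014 M; second substrate 2.2 equiv; run made earlier
- spring: starting material 0.028 M; second substrate 1.5 equiv; run made earlier
- flask: starting material 0.014 M; second substrate 1.50 equiv

- dusk (time / min: target / %): 15.0: 0.7; 40.0: 2.1; 80.0: 5.9; 120: 12.0
- dawn (time / min: target / %): 15.0: 1.9; 40.0: 2.1; 80.0: 8.8; 120: 12.4
- spring (time / min: target / %): 10.0: 1.8; 20.0: 2.6; 50.0: 6.6; 120: 12.9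

(scatter of a reading: 1 percentage point)

1. apparent order in free enzyme when 50% of the starting material are converted (percent change of the rate of making target for one percent more free enzyme charged)

The meeting opened on that comparison. The first speaker noted that at 120 min dawn, with 2.2 equiv of second substrate, lay within the scatter of 1 percentage point of dusk, with 1 equiv, though at 80.0 min the two read 8.8% and 5.9%, and she proposed averaging the two at the later time. The second speaker objected that no run changes the enzyme by itself, so the effects of c(starting material) and of the enzyme are read together. I proposed dividing spring's average rate up to 120 min by the mean of the average rates of dusk and dawn over the same time, so that time drops out, and taking the logarithm of that over the logarithm of the charge ratio. This gives 1.08, the charge exponent: the percent change of rate for one percent more of the whole charge at fixed equivalents. It is a reading, uncertain in its first decimal, and enzyme and starting material share it. My own figure for the enzyme is therefore about 1.08, assuming that the order in starting material is near zero and that the exponent holds up to 50% conversion, neither of which these runs can show.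

The forecast gave 1, lower than mine, with a range of 0.7 to 1.4, reached “from mechanism rather than direct measurement”.

The flask gives an order of 0.96 at 50% conversion.

    starting material + free enzyme ⇌ first complex (K = 60.0 M⁻¹, k = 1.50 × 10⁶ M⁻¹ h⁻¹)
    first complex ⇌ loaded enzyme + first product (K = 0.0100 M, k = 2000 h⁻¹)
    second substrate + loaded enzyme ⇌ second complex (K = 91.0 M⁻¹, k = 1.30 × 10⁵ M⁻¹ h⁻¹)
    second complex → free enzyme + target (k = 130 h⁻¹)
    2 second complex ⇌ resting dimer, settled at all times (K = 29000 M⁻¹)

Resting dimer, outside the working round and counted as two, held 14.6% of the catalyst after 2.00 h and 1.35% after 20.0 h. The flask has half of spring's charge at the same 1.50 equiv, so the charge exponent scales spring's 12.9% to 12.2% of target, and after 2.00 h the flask holds 11.7%.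

The runs are simulated with made-up constants.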